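## Retrosynthetic overview

- The target is two (−)-fisetinidol units bonded through C4 (4α, 3,4-trans) to C6 and C8 of 4'-O-methyl-(+)-catechin; the last operation is removal of six benzyl ethers.
- Both interflavanyl C4–aryl bonds and both O1–C2 bonds of the upper units are cut together: hexabenzyl triflavanoid ⇒ 4'-O-methylcatechin + 2 × an acyclic phenolic epoxy carbinol (one flask: two epoxide-opening ring closures, two Friedel–Crafts alkylations).
- Epoxy carbinol ⇒ (2R,3S)-chalcone epoxide (Juliá–Colonna) ⇒ chalcone ⇒ 2'-allyloxy-4'-benzyloxyacetophenone + 3,4-bis(benzyloxy)benzaldehyde.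
- 4'-O-Methylcatechin ⇒ (+)-catechin, which supplies the lower pyran ring and its two stereocentres.
- Ring order: catechin heterocycle (bought) → both fisetinidol pyran rings together in step 6; no ring is made afterwards.

Assumption: the carbinol carbon made in step 5 (and C4 of the flavan-3,4-diol formed from it) is carried as a mixture of epimers and drawn without configuration, because this centre is ionised in step 6.

## Route

Step 1
Reactants: 1 (+)-catechin
Product: 2 4'-O-methyl-(+)-catechin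
Conditions: MeI (1.0 equiv), K2CO3 (1.0 equiv), acetone, 25 °C, ultrasound, 3 h; silica gel, then reversed-phase chromatography
Reagents that add atoms: iodomethane, CI
Why: Williamson O-methylation, expected to occur mainly on the catechol ring (the most acidic site), giving the 4'- and 3'-methyl ethers in comparable amounts, from which the 4'-isomer (NOE from OMe to H-5') is isolated in an estimated 20% yield; no stereocentre is touched.

Step 2
Reactants: 3 1-[4-(benzyloxy)-2-hydroxyphenyl]ethan-1-one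
Product: 4 1-[4-(benzyloxy)-2-(prop-2-en-1-yloxy)phenyl]ethan-1-one
Conditions: allyl bromide (1.3 equiv), K2CO3 (2 equiv), DMF, 60 °C, 6 h
Reagents that add atoms: allyl bromide (3-bromoprop-1-ene), C=CCBr
Why: Williamson etherification of the hydrogen-bonded ortho-phenol masks it against Algar–Flynn–Oyamada cyclisation in step 4 with a group that can later be removed without acid.

Step 3
Reactants: 4 1-[4-(benzyloxy)-2-(prop-2-en-1-yloxy)phenyl]ethan-1-one; 5 3,4-bis(benzyloxy)benzaldehyde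
Product: 6 (2E)-1-[4-(benzyloxy)-2-(prop-2-en-1-yloxy)phenyl]-3-[3,4-bis(benzyloxy)phenyl]prop-2-en-1-one
Conditions: KOH (3 equiv), EtOH–THF 3:1, 25 °C, 24 h
Reagents that add atoms: none
Why: Claisen–Schmidt condensation (aldol addition then E1cB loss of water) gives the conjugated E-enone as the thermodynamic product.

Step 4
Reactants: 6 (2E)-1-[4-(benzyloxy)-2-(prop-2-en-1-yloxy)phenyl]-3-[3,4-bis(benzyloxy)phenyl]prop-2-en-1-one
Product: 7 [4-(benzyloxy)-2-(prop-2-en-1-yloxy)phenyl]{(2R,3S)-3-[3,4-bis(benzyloxy)phenyl]oxiran-2-yl}methanone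
Conditions: immobilised poly-L-leucine, urea–H2O2 (1.5 equiv), DBU (1.5 equiv), THF, 25 °C, 24 h; recrystallisation
Reagents that add atoms: urea–hydrogen peroxide adduct, OO.NC(N)=O
Why: Juliá–Colonna epoxidation (polypeptide-catalysed asymmetric Weitz–Scheffer reaction) in which the helical poly-L-leucine directs hydroperoxide to the enone face that gives the (2R,3S) trans-epoxide, fixing the later C3 (retained) and C2 (inverted in step 6) of each fisetinidol unit, with recrystallisation raising the ee.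

Step 5
Reactants: 7 [4-(benzyloxy)-2-(prop-2-en-1-yloxy)phenyl]{(2R,3S)-3-[3,4-bis(benzyloxy)phenyl]oxiran-2-yl}methanone
Product: 9 5-(benzyloxy)-2-[(RS)-{(2S,3S)-3-[3,4-bis(benzyloxy)phenyl]oxiran-2-yl}(hydroxy)methyl]phenol, via allyl-protected epoxy alcohol 8 (not isolated)
Conditions: NaBH4 (2.5 equiv), THF–MeOH 4:1, 0 °C, 30 min; then Pd(PPh3)4 (2 mol%), 0 → 20 °C, 1 h; pH 7 phosphate buffer, quick filtration through Et3N-deactivated silica; used at once
Reagents that add atoms: none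
Why: Borohydride reduction of the aryl ketone is followed in the same flask by Pd(PPh3)4-catalysed Tsuji–Trost-type reductive cleavage of the aryl allyl ether with hydride as allyl acceptor (propene is lost), which spares benzyl ethers and the epoxide under cold, non-acidic conditions; the new carbinol centre need not be controlled.

Step 6
Reactants: 9 5-(benzyloxy)-2-[(RS)-{(2S,3S)-3-[3,4-bis(benzyloxy)phenyl]oxiran-2-yl}(hydroxy)methyl]phenol (2.6 equiv); 2 4'-O-methyl-(+)-catechin (1.0 equiv)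
Product: 13 bis(7,3',4'-tri-O-benzylfisetinidol)-(4α→6:4α→8)-4'-O-methylcatechin, via tri-O-benzyl flavan-3,4-diol 10 (not isolated), via 8-linked biflavanoid 11 (not isolated), via 6-linked biflavanoid 12 (not isolated)
Conditions: TsOH·H2O (0.3 equiv), 1,4-dioxane–CH2Cl2 1:1, 9 added over 2 h at 0 °C, then 25 °C, 16 h; silica gel, then preparative HPLC (all-trans isomer separated from 3,4-cis isomers)
Reagents that add atoms: none
Why: Proposed new method: under catalytic TsOH the phenol of each molecule of 9 opens its own electron-rich benzylic epoxide in a 6-endo mode with inversion (closest known reaction: acid-promoted phenol–epoxide cyclisation to 2,3-trans-flavan-3-ols) to give 2,3-trans diol 10, whose doubly oxygen-activated C4 hydroxyl then ionises and is captured by C8 and C6 of the phloroglucinol ring of 2 (closest known reaction: acid-catalysed Friedel–Crafts condensation of flavan-3,4-diols with catechin), the arene entering anti to the 3-hydroxyl of the half-chair cation so that both new C4 centres are 3,4-trans (4α, 4S) while C2 and C3 of both new pyran rings come from the epoxide of 7; ring closure is expected to run first because ionisation of a carbinol next to the electron-withdrawing epoxide is slow and needs an external nucleophile.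

Step 7
Reactants: 13 bis(7,3',4'-tri-O-benzylfisetinidol)-(4α→6:4α→8)-4'-O-methylcatechin
Product: 14 fisetinidol-(4α→8)-[fisetinidol-(4α→6)]-4'-O-methylcatechin (target, CNP0209850.1)
Conditions: H2 (1 atm), Pd(OH)2/C (20 wt%), THF–MeOH 1:1, 25 °C, 12 h; Sephadex LH-20
Reagents that add atoms: none
Why: Catalytic hydrogenolysis removes the six benzyl ethers as toluene while the methyl ether, the pyran C2–O bonds and the 5-deoxy interflavanyl bonds are stable, so no stereocentre is affected.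

## Compound list

1 | (+)-catechin, (2R,3S)-2-(3,4-dihydroxyphenyl)-3,4-dihydro-2H-chromene-3,5,7-triol | Oc1ccc([C@H]2Oc3cc(O)cc(O)c3C[C@@H]2O)cc1O | starting material
2 | 4'-O-methyl-(+)-catechin, (2R,3S)-2-(3-hydroxy-4-methoxyphenyl)-3,4-dihydro-2H-chromene-3,5,7-triol | COc1ccc([C@H]2Oc3cc(O)cc(O)c3C[C@@H]2O)cc1O | intermediate
3 | 1-[4-(benzyloxy)-2-hydroxyphenyl]ethan-1-one | CC(=O)c1ccc(OCc2ccccc2)cc1O | starting material
4 | 1-[4-(benzyloxy)-2-(prop-2-en-1-yloxy)phenyl]ethan-1-one | CC(=O)c1ccc(OCc2ccccc2)cc1OCC=C | intermediate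
5 | 3,4-bis(benzyloxy)benzaldehyde | O=Cc1ccc(OCc2ccccc2)c(OCc2ccccc2)c1 | starting material
6 | (2E)-1-[4-(benzyloxy)-2-(prop-2-en-1-yloxy)phenyl]-3-[3,4-bis(benzyloxy)phenyl]prop-2-en-1-one | C=CCOc1cc(OCc2ccccc2)ccc1C(=O)/C=C/c1ccc(OCc2ccccc2)c(OCc2ccccc2)c1 | intermediate
7 | [4-(benzyloxy)-2-(prop-2-en-1-yloxy)phenyl]{(2R,3S)-3-[3,4-bis(benzyloxy)phenyl]oxiran-2-yl}methanone (trans-epoxide) | C=CCOc1cc(OCc2ccccc2)ccc1C(=O)[C@@H]1O[C@H]1c1ccc(OCc2ccccc2)c(OCc2ccccc2)c1 | intermediate
8 | (RS)-[4-(benzyloxy)-2-(prop-2-en-1-yloxy)phenyl]{(2S,3S)-3-[3,4-bis(benzyloxy)phenyl]oxiran-2-yl}methanol (carbinol epimers; trans-epoxide) | C=CCOc1cc(OCc2ccccc2)ccc1C(O)[C@@H]1O[C@H]1c1ccc(OCc2ccccc2)c(OCc2ccccc2)c1 | intermediate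
9 | 5-(benzyloxy)-2-[(RS)-{(2S,3S)-3-[3,4-bis(benzyloxy)phenyl]oxiran-2-yl}(hydroxy)methyl]phenol (carbinol epimers) | Oc1cc(OCc2ccccc2)ccc1C(O)[C@@H]1O[C@H]1c1ccc(OCc2ccccc2)c(OCc2ccccc2)c1 | intermediate
10 | (2R,3S,4RS)-7-(benzyloxy)-2-[3,4-bis(benzyloxy)phenyl]-3,4-dihydro-2H-chromene-3,4-diol (2,3-trans; C4 epimers) | OC1c2ccc(OCc3ccccc3)cc2O[C@H](c2ccc(OCc3ccccc3)c(OCc3ccccc3)c2)[C@H]1O | intermediate
11 | 7,3',4'-tri-O-benzylfisetinidol-(4α→8)-4'-O-methylcatechin; upper unit (2R,3S,4S), lower unit (2R,3S) | COc1ccc([C@H]2Oc3c(c(O)cc(O)c3[C@@H]3c4ccc(OCc5ccccc5)cc4O[C@H](c4ccc(OCc5ccccc5)c(OCc5ccccc5)c4)[C@H]3O)C[C@@H]2O)cc1O | intermediate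
12 | 7,3',4'-tri-O-benzylfisetinidol-(4α→6)-4'-O-methylcatechin; upper unit (2R,3S,4S), lower unit (2R,3S) | COc1ccc([C@H]2Oc3cc(O)c([C@@H]4c5ccc(OCc6ccccc6)cc5O[C@H](c5ccc(OCc6ccccc6)c(OCc6ccccc6)c5)[C@H]4O)c(O)c3C[C@@H]2O)cc1O | intermediate
13 | (2R,3S)-6,8-bis{(2R,3S,4S)-7-(benzyloxy)-2-[3,4-bis(benzyloxy)phenyl]-3-hydroxy-3,4-dihydro-2H-chromen-4-yl}-2-(3-hydroxy-4-methoxyphenyl)-3,4-dihydro-2H-chromene-3,5,7-triol | COc1ccc([C@H]2Oc3c(c(O)c([C@@H]4c5ccc(OCc6ccccc6)cc5O[C@H](c5ccc(OCc6ccccc6)c(OCc6ccccc6)c5)[C@H]4O)c(O)c3[C@@H]3c4ccc(OCc5ccccc5)cc4O[C@H](c4ccc(OCc5ccccc5)c(OCc5ccccc5)c4)[C@H]3O)C[C@@H]2O)cc1O | intermediate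
14 | (2R,3S)-6,8-bis[(2R,3S,4S)-2-(3,4-dihydroxyphenyl)-3,7-dihydroxy-3,4-dihydro-2H-chromen-4-yl]-2-(3-hydroxy-4-methoxyphenyl)-3,4-dihydro-2H-chromene-3,5,7-triol | COc1ccc([C@H]2Oc3c(c(O)c([C@@H]4c5ccc(O)cc5O[C@H](c5ccc(O)c(O)c5)[C@H]4O)c(O)c3[C@@H]3c4ccc(O)cc4O[C@H](c4ccc(O)c(O)c4)[C@H]3O)C[C@@H]2O)cc1O | target

## Step count and risks

Total step count: 7. Longest linear sequence: 6 steps (3 → 4 → 6 → 7 → 9 → 13 → 14); step 1 is a one-step side branch.

The three steps most likely to fail are 6, 5 and 1.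

**Step 6.** The risks are low 3,4-trans selectivity at one or both C4 centres, incomplete second substitution at C6, and ionisation of the carbinol of 9 before ring closure. The fallback separates ring closure from coupling and replaces acid by thiophilic activation. It sets out from 9 and comes back at 13. Compound 9 is cyclised alone (PPTS, CH2Cl2, 0 °C) to the flavan-3,4-diol 10, which is isolated. Compound 10 is converted with phenylmethanethiol and catalytic TsOH into (2R,3R,4RS)-4-(benzylsulfanyl)-7-(benzyloxy)-2-[3,4-bis(benzyloxy)phenyl]-3,4-dihydro-2H-chromen-3-ol F7. This thioether (2.5 equiv) is activated with AgBF4 in THF at 0 °C in the presence of 2, which gives 13 under near-neutral conditions.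

**Step 5.** The risks are that the liberated phenoxide attacks the epoxide under the basic conditions (possibly in the 5-exo mode), that the hydride opens the benzylic epoxide, or that 9 decomposes on handling. The fallback closes the ring at the ketone oxidation level, where 6-endo closure is well behaved. It sets out from 7 and comes back at 10. Pd(PPh3)4 with K2CO3 in MeOH–THF removes the allyl group of 7. The resulting [4-(benzyloxy)-2-hydroxyphenyl]{(2R,3S)-3-[3,4-bis(benzyloxy)phenyl]oxiran-2-yl}methanone F5 closes in the same flask, with inversion at the benzylic carbon, to (2R,3R)-7-(benzyloxy)-2-[3,4-bis(benzyloxy)phenyl]-3-hydroxy-2,3-dihydro-4H-chromen-4-one F6. NaBH4 in EtOH–THF at 0 °C reduces F6 to 10 (mainly the 4R epimer), which then replaces 9 in step 6.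

**Step 1.** The risk is the poor 3'/4' selectivity and a difficult separation of the free phenols. The fallback moves the methylation to a protected intermediate in which only the catechol can react and the regioisomers separate on ordinary silica. It sets out from 1 and comes back at 2. Compound 1 is treated with dichlorodiphenylmethane and K2CO3 in MeCN to give 3',4'-O-(diphenylmethylene)-(+)-catechin F1. BnBr and K2CO3 in DMF give 5,7-di-O-benzyl-3',4'-O-(diphenylmethylene)-(+)-catechin F2. Aqueous acetic acid at 80 °C removes the ketal to give 5,7-di-O-benzyl-(+)-catechin F3. MeI (1.0 equiv) and K2CO3 in acetone, followed by chromatographic removal of the 3'-regioisomer, give 5,7-di-O-benzyl-4'-O-methyl-(+)-catechin F4. Hydrogenolysis (H2, Pd(OH)2/C) of F4 gives 2.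

## Further compounds

F1 | step 1 | 3',4'-O-(diphenylmethylene)-(+)-catechin | C1(c2ccccc2)(c2ccccc2)Oc2ccc([C@H]3Oc4cc(O)cc(O)c4C[C@@H]3O)cc2O1
F2 | step 1 | 5,7-di-O-benzyl-3',4'-O-(diphenylmethylene)-(+)-catechin | C1(c2ccccc2)(c2ccccc2)Oc2ccc([C@H]3Oc4cc(OCc5ccccc5)cc(OCc5ccccc5)c4C[C@@H]3O)cc2O1
F3 | step 1 | 5,7-di-O-benzyl-(+)-catechin | Oc1ccc([C@H]2Oc3cc(OCc4ccccc4)cc(OCc4ccccc4)c3C[C@@H]2O)cc1O
F4 | step 1 | 5,7-di-O-benzyl-4'-O-methyl-(+)-catechin | COc1ccc([C@H]2Oc3cc(OCc4ccccc4)cc(OCc4ccccc4)c3C[C@@H]2O)cc1O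
F5 | step 5 | [4-(benzyloxy)-2-hydroxyphenyl]{(2R,3S)-3-[3,4-bis(benzyloxy)phenyl]oxiran-2-yl}methanone | Oc1cc(OCc2ccccc2)ccc1C(=O)[C@@H]1O[C@H]1c1ccc(OCc2ccccc2)c(OCc2ccccc2)c1
F6 | step 5 | (2R,3R)-7-(benzyloxy)-2-[3,4-bis(benzyloxy)phenyl]-3-hydroxy-2,3-dihydro-4H-chromen-4-one | O=C1c2ccc(OCc3ccccc3)cc2O[C@H](c2ccc(OCc3ccccc3)c(OCc3ccccc3)c2)[C@H]1O
F7 | step 6 | (2R,3R,4RS)-4-(benzylsulfanyl)-7-(benzyloxy)-2-[3,4-bis(benzyloxy)phenyl]-3,4-dihydro-2H-chromen-3-ol | c1ccccc1CSC1c2ccc(OCc3ccccc3)cc2O[C@H](c2ccc(OCc3ccccc3)c(OCc3ccccc3)c2)[C@H]1O
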